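## Retrosynthetic overview

1. Rings A and B are bought as 3,5-dimethoxyphenol (1) and 3,5-dihydroxybenzoic acid (2).
2. Aryl–carbonyl disconnection: BF3-mediated ortho-acylation of 1 by 2, steered by boron chelate 3, gives the unprotected triphenolic benzophenone 4.
3. Pyran disconnection (O1–C2 and C4–C4a): prenal (5) condenses on ring B of 4 to ortho-quinone methide 6, the species the biosynthesis reaches by dehydrogenating an ortho-prenyl resorcinol; 6 closes by oxa-6π electrocyclisation to target 7.
4. Ring order: A and B preformed, pyran ring C last, on the fully unprotected benzophenone (no protecting groups, two steps).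

Assumption: the target has no stereocentre and no stereogenic alkene, so it is achiral and needs no enantiocontrol.
Assumption: the route has only two steps, so the closing ranking names three points of failure spread over these two steps (two for step 2, one for step 1).
Locants used below: on ring B, C1' carries the carbonyl and C3'/C5' the hydroxyls; C2'/C6' are equivalent and lie next to the carbonyl; C4' lies between the two hydroxyls.

## Route

Step 1
Reactants: 1 3,5-dimethoxyphenol; 2 3,5-dihydroxybenzoic acid
Product: 4 (3,5-dihydroxyphenyl)(2-hydroxy-4,6-dimethoxyphenyl)methanone, via difluoroboron chelate 3 (not isolated)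
Conditions: 1 (2 equiv), BF3·OEt2 (neat, 8 equiv), 95 °C, 4 h; then MeOH/H2O, 65 °C
Reagents that add atoms: none
Why: BF3-promoted Friedel–Crafts acylation (O-acylation/Fries manifold) of the far more electron-rich ring of 1 by the free acid, in which the acyl group settles ortho to the phenol because that isomer is trapped as the six-membered difluoroboron chelate 3, hydrolysed to 4 in the methanol–water work-up; ring B of 2 is deactivated by its own carboxyl group and does not acylate itself, and no stereocentre is formed.

Step 2
Reactants: 4 (3,5-dihydroxyphenyl)(2-hydroxy-4,6-dimethoxyphenyl)methanone; 5 3-methylbut-2-enal (prenal)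
Product: 7 (7-hydroxy-2,2-dimethyl-2H-chromen-5-yl)(2-hydroxy-4,6-dimethoxyphenyl)methanone, via ortho-quinone methide 6 (not isolated)
Conditions: 5 (1.1 equiv), ethylenediammonium diacetate (EDDA, 20 mol%), toluene/DMF 5:1, 100 °C, 8 h
Reagents that add atoms: none
Why: Amine-catalysed Knoevenagel-type condensation followed by oxa-6π electrocyclisation (formal [3+3] chromene annulation): the iminium of prenal is attacked by ring-B carbon C2' (ortho to one free phenol, para to the other, two equivalent sites), loss of the amine gives ortho-quinone methide 6 and 6 closes to the 2H-pyran; ring A stays out because its only phenol is locked in the hydrogen bond to the ketone, attack at C4' between the two hydroxyls is the competing pathway and that isomer is removed by chromatography, and no stereocentre is formed.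

## Compound list

1 | 3,5-dimethoxyphenol | COc1cc(O)cc(OC)c1 | starting material
2 | 3,5-dihydroxybenzoic acid | OC(=O)c1cc(O)cc(O)c1 | starting material
3 | 2,2-difluoro-4-(3,5-dihydroxyphenyl)-5,7-dimethoxy-1,3,2-benzodioxaborinine (difluoroboron chelate of 4; BF2 bridges the phenol oxygen and the ketone oxygen) | COc1cc(OC)c2c(c1)O[B-](F)(F)[O+]=C2c1cc(O)cc(O)c1 | intermediate
4 | (3,5-dihydroxyphenyl)(2-hydroxy-4,6-dimethoxyphenyl)methanone | COc1cc(O)c(C(=O)c2cc(O)cc(O)c2)c(OC)c1 | intermediate
5 | 3-methylbut-2-enal (prenal) | CC(C)=CC=O | starting material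
6 | (6Z)-3-hydroxy-5-(2-hydroxy-4,6-dimethoxybenzoyl)-6-(3-methylbut-2-en-1-ylidene)cyclohexa-2,4-dien-1-one (ortho-quinone methide) | COc1cc(O)c(C(=O)C2=CC(O)=CC(=O)/C2=C\C=C(C)C)c(OC)c1 | intermediate
7 | (7-hydroxy-2,2-dimethyl-2H-chromen-5-yl)(2-hydroxy-4,6-dimethoxyphenyl)methanone | COc1cc(O)c(C(=O)c2cc(O)cc3c2C=CC(C)(C)O3)c(OC)c1 | target

## Step count and risks

Total step count: 2. Longest linear sequence: 2 steps (1 → 4 → 7).

**Risk 1: step 2, regiochemistry on ring B.** Carbon C4' between the two hydroxyls competes with C2'/C6'. It is less hindered than the position next to the twisted aroyl group, and by analogy with 5-substituted resorcinols the 5-hydroxy-7-aroyl chromene isomer may even be the major product. Only the two-fold statistical weight of C2'/C6' and their para relationship to a phenol favour 7. The isomers are told apart by HMBC: in 7 the ketone carbon correlates with one aromatic proton (H-6), in the unwanted isomer with two.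

Fallback (blocking group instead of intrinsic selectivity): it sets out from 1 and costs one extra step.
- 1 is acylated under the step 1 conditions with purchased 4-bromo-3,5-dihydroxybenzoic acid F1. Through bromo difluoroboron chelate F2 (not isolated) this gives (4-bromo-3,5-dihydroxyphenyl)(2-hydroxy-4,6-dimethoxyphenyl)methanone F3, in which C4' is blocked.
- Prenal 5 and EDDA as in step 2 can then only engage C2'/C6'. Through bromo ortho-quinone methide F4 (not isolated) they give (8-bromo-7-hydroxy-2,2-dimethyl-2H-chromen-5-yl)(2-hydroxy-4,6-dimethoxyphenyl)methanone F5.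
- Hydrodebromination (Pd(OAc)2, PPh3, HCO2Na, DMF, 90 °C) is expected to leave the chromene alkene untouched and brings the sequence back to the route at 7.

**Risk 2: step 1.** An aryl carboxylic acid is a sluggish acylating agent under BF3. The free phenols of 2 can form aryl esters (depside oligomers). Some para acylation (4-hydroxy-2,6-dimethoxy isomer) is possible.

Fallback (activated, phenol-masked acyl donor with metal-templated ortho delivery): it sets out from 2.
- Acetylation (Ac2O, pyridine) gives 3,5-diacetoxybenzoic acid F6, and SOCl2 (cat. DMF, reflux) gives 3,5-diacetoxybenzoyl chloride F7.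
- TiCl4-mediated ortho-acylation of 1 with F7 (ClCH2CH2Cl, 0 to 60 °C) gives 5-(2-hydroxy-4,6-dimethoxybenzoyl)-1,3-phenylene diacetate F8; the titanium phenoxide of 1 delivers the acyl group to the ortho carbon.
- K2CO3 in MeOH at room temperature removes both acetates and the sequence comes back to the route at 4.

**Risk 3: step 2, conversion and over-reaction.** This is a second, independent failure mode. Ring B is deactivated by the meta acyl group, so the intermolecular iminium condensation may stall. Alternatively the product's remaining phenol may take up a second prenal to give a bis-chromene.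

Fallback (intramolecular delivery by sigmatropic rearrangement instead of intermolecular condensation): it sets out from 4.
- Mono-O-alkylation of one ring-B phenol with 3-chloro-3-methylbut-1-yne (K2CO3, KI, CuI cat., acetone, reflux) gives (3-hydroxy-5-((2-methylbut-3-yn-2-yl)oxy)phenyl)(2-hydroxy-4,6-dimethoxyphenyl)methanone F9, which is purified. The chelated ring-A phenol does not react.
- Heating F9 in xylene at 140 °C triggers the aromatic propargyl Claisen rearrangement. Known meta-substituent effects steer it to C2' (towards the meta acyl group, away from the meta hydroxyl).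
- This gives allenyl phenol (3,5-dihydroxy-2-(3-methylbuta-1,2-dien-1-yl)phenyl)(2-hydroxy-4,6-dimethoxyphenyl)methanone F10 (not isolated), whose 1,5-hydrogen shift delivers 6.
- The sequence thus comes back to the route at 6, which closes to 7 as in step 2.

## Further compounds

F1 | step 2 | 4-bromo-3,5-dihydroxybenzoic acid (purchased) | OC(=O)c1cc(O)c(Br)c(O)c1
F2 | step 2 | 4-(4-bromo-3,5-dihydroxyphenyl)-2,2-difluoro-5,7-dimethoxy-1,3,2-benzodioxaborinine (bromo difluoroboron chelate) | COc1cc(OC)c2c(c1)O[B-](F)(F)[O+]=C2c1cc(O)c(Br)c(O)c1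
F3 | step 2 | (4-bromo-3,5-dihydroxyphenyl)(2-hydroxy-4,6-dimethoxyphenyl)methanone | COc1cc(O)c(C(=O)c2cc(O)c(Br)c(O)c2)c(OC)c1
F4 | step 2 | (6Z)-2-bromo-3-hydroxy-5-(2-hydroxy-4,6-dimethoxybenzoyl)-6-(3-methylbut-2-en-1-ylidene)cyclohexa-2,4-dien-1-one (bromo ortho-quinone methide) | COc1cc(O)c(C(=O)C2=CC(O)=C(Br)C(=O)/C2=C\C=C(C)C)c(OC)c1
F5 | step 2 | (8-bromo-7-hydroxy-2,2-dimethyl-2H-chromen-5-yl)(2-hydroxy-4,6-dimethoxyphenyl)methanone | COc1cc(O)c(C(=O)c2cc(O)c(Br)c3c2C=CC(C)(C)O3)c(OC)c1
F6 | step 1 | 3,5-diacetoxybenzoic acid | CC(=O)Oc1cc(OC(C)=O)cc(C(=O)O)c1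
F7 | step 1 | 3,5-diacetoxybenzoyl chloride | CC(=O)Oc1cc(OC(C)=O)cc(C(=O)Cl)c1
F8 | step 1 | 5-(2-hydroxy-4,6-dimethoxybenzoyl)-1,3-phenylene diacetate | COc1cc(O)c(C(=O)c2cc(OC(C)=O)cc(OC(C)=O)c2)c(OC)c1
F9 | step 2 | (3-hydroxy-5-((2-methylbut-3-yn-2-yl)oxy)phenyl)(2-hydroxy-4,6-dimethoxyphenyl)methanone | COc1cc(O)c(C(=O)c2cc(O)cc(OC(C)(C)C#C)c2)c(OC)c1
F10 | step 2 | (3,5-dihydroxy-2-(3-methylbuta-1,2-dien-1-yl)phenyl)(2-hydroxy-4,6-dimethoxyphenyl)methanone | COc1cc(O)c(C(=O)c2cc(O)cc(O)c2C=C=C(C)C)c(OC)c1
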